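Everything rests on cutting the carbocycle of each quinoline at C4a–C5 and C8–C8a. Going round that ring, C5 holds the pyrrole carbon, C6 and C7 hold oxygen and C8 holds only hydrogen. C5–C8 therefore map atom for atom onto C2–C5 of 2-allyl-3,4-dimethoxyfuran, while C4a and C8a are C3 and C2 of a pyridine. A single Diels–Alder reaction of 2,3-pyridyne, released by fluoride from 3-(trimethylsilyl)pyridin-2-yl triflate, should close the ring with all four substituents in place. The allyl group is a masked acetaldehyde. Two such aldehydes and an (S)-3-methylazecane-bearing propylamine are then joined to the pyrrole, and four methyl ethers are removed last.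

Key step: step 4

Remarks on the chemistry:
- The cycloadduct is racemic and one enantiomer is drawn. Both bridgehead centres disappear on aromatisation.
- The only stereocentre of the target, azecane C3, is S. It comes unchanged from the (R)-hydroxy ester provided the hydroxymethyl carbon ends as C2 (bound to nitrogen) and the ester carbon as C4. The opposite orientation would give the enantiomer.
- 3,4-Dimethoxyfuran, 1-bromo-6-chlorohexane and tert-butyl [(2-nitrophenyl)sulfonyl]carbamate are assumed to be purchasable.

Step 1
Reactants: 1 3-bromopyridin-2-ol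
Product: 2 3-bromo-2-[(trimethylsilyl)oxy]pyridine
Conditions: (Me3Si)2NH, THF, reflux; volatiles removed in vacuo, used crude
Reagents that add atoms: hexamethyldisilazane, C[Si](C)(C)N[Si](C)(C)C
Why: Silazane O-silylation of the hydroxypyridine tautomer is driven by loss of ammonia and leaves no acidic proton or salt that would consume the organolithium of step 2.

Step 2
Reactants: 2 3-bromo-2-[(trimethylsilyl)oxy]pyridine
Product: 5 3-(trimethylsilyl)pyridin-2-yl trifluoromethanesulfonate, via 3-lithio-2-[(trimethylsilyl)oxy]pyridine 3 (not isolated), via lithium 3-(trimethylsilyl)pyridin-2-olate 4 (not isolated)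
Conditions: n-BuLi, THF, −90 °C; then Tf2O, −90 °C → rt
Reagents that add atoms: trifluoromethanesulfonic anhydride, O=S(=O)(OS(=O)(=O)C(F)(F)F)C(F)(F)F
Why: Bromine–lithium exchange gives 3, whose carbanion takes silicon from the neighbouring oxygen in a retro-Brook 1,3-shift, and the pyridinolate 4 so unmasked is sulfonylated on oxygen by Tf2O, the standard sequence for ortho-silylaryl triflates from ortho-bromophenols.

Step 3
Reactants: 6 3,4-dimethoxyfuran; 7 allyl bromide
Product: 9 2-allyl-3,4-dimethoxyfuran, via 2-lithio-3,4-dimethoxyfuran 8 (not isolated)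
Conditions: n-BuLi (1.0 equiv), THF, −78 → 0 °C; then 7, −78 °C → rt; basic alumina
Reagents that add atoms: none
Why: Directed α-lithiation of the furan next to the ring oxygen and a methoxy group, followed by SN2 alkylation with the reactive allylic bromide, should give the monosubstituted furan because only one equivalent of base is used.

Step 4
Reactants: 5 3-(trimethylsilyl)pyridin-2-yl trifluoromethanesulfonate; 9 2-allyl-3,4-dimethoxyfuran
Product: 11 (±)-5-allyl-6,7-dimethoxy-5,8-dihydro-5,8-epoxyquinoline, via 2,3-pyridyne 10 (not isolated)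
Conditions: CsF (5 equiv), MeCN, rt; 5 (2 equiv) added by syringe pump to 9 (1 equiv); basic alumina
Reagents that add atoms: none
Why: Fluoride attacks the silicon of 5, triflate leaves from the neighbouring carbon, and the hetaryne 10 is intercepted by the furan diene in a concerted but asynchronous [4+2] cycloaddition, the known Diels–Alder trapping of fluoride-generated pyridynes by furans. The six-membered carbocycle C4a–C5–C6–C7–C8–C8a closes by intermolecular cycloaddition, both new bonds (C8–C8a and C4a–C5) arising in one event with the furan oxygen left as a 5,8-bridge. The bridgeheads C5 and C8 are new stereocentres whose relative configuration is dictated by suprafacial addition and the one-atom bridge, and no absolute control is needed because 11 is racemic and both centres become sp2 in step 5. Regioselectivity is required: the ring nitrogen polarises the strained bond so that C2 of 10 is the acceptor end, and the leading bond should form to the unsubstituted, less hindered and more nucleophilic C5 of 9, which sends the allyl-bearing C2 to pyridyne C3 and hence to quinoline C5. Chemoselectivity for the diene over an ene reaction of the allyl group is secured by the two methoxy donors, which raise the furan HOMO. Slow addition keeps the stationary concentration of 10 low against a high concentration of diene, which disfavours its capture by pyridine nitrogen or fluoride.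

Step 5
Reactants: 11 (±)-5-allyl-6,7-dimethoxy-5,8-dihydro-5,8-epoxyquinoline
Product: 12 5-allyl-6,7-dimethoxyquinoline
Conditions: TiCl4, Zn dust, THF, reflux 1 h; then 11, 0 °C → reflux; aq K2CO3, filtration
Reagents that add atoms: none
Why: Reductive deoxygenation of a 1,4-epoxy-1,4-dihydroarene by low-valent titanium is driven by the strong Ti–O bond and by aromatisation, and zinc is chosen as the reductant because a hydride source together with titanium would hydrometalate the terminal alkene.

Step 6
Reactants: 13 methyl (R)-3-hydroxy-2-methylpropanoate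
Product: 14 methyl (R)-3-[(tert-butyldimethylsilyl)oxy]-2-methylpropanoate
Conditions: TBSCl, imidazole, CH2Cl2, rt
Reagents that add atoms: tert-butyldimethylsilyl chloride, CC(C)(C)[Si](C)(C)Cl
Why: Silyl ether formation on the primary alcohol under imidazole catalysis is too weakly basic to enolise the ester or to provoke β-elimination, so the stereocentre stays R.

Step 7
Reactants: 14 methyl (R)-3-[(tert-butyldimethylsilyl)oxy]-2-methylpropanoate
Product: 15 (S)-3-[(tert-butyldimethylsilyl)oxy]-2-methylpropan-1-ol
Conditions: i-Bu2AlH (2.2 equiv), CH2Cl2, −78 → 0 °C; aq potassium sodium tartrate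
Reagents that add atoms: none
Why: Hydride reduction of the ester to the primary alcohol does not touch the α-carbon, so the spatial arrangement is kept and only the descriptor changes to S through the new CIP ranking.

Step 8
Reactants: 15 (S)-3-[(tert-butyldimethylsilyl)oxy]-2-methylpropan-1-ol
Product: 16 (R)-3-[(tert-butyldimethylsilyl)oxy]-2-methylpropyl 4-methylbenzenesulfonate
Conditions: TsCl, Et3N, DMAP (cat.), CH2Cl2, 0 °C → rt
Reagents that add atoms: 4-toluenesulfonyl chloride, Cc1ccc(cc1)S(=O)(=O)Cl
Why: Sulfonylation of the primary alcohol makes the former ester carbon the electrophilic end of the three-carbon unit, which fixes that the silyloxymethyl carbon will later carry nitrogen.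

Step 9
Reactants: 16 (R)-3-[(tert-butyldimethylsilyl)oxy]-2-methylpropyl 4-methylbenzenesulfonate; 17 1-bromo-6-chlorohexane
Product: 19 (S)-tert-butyl[(9-chloro-2-methylnonyl)oxy]dimethylsilane, via 6-chlorohexylmagnesium bromide 18 (not isolated)
Conditions: 17, Mg, THF, 35 °C; then 16, Li2CuCl4 (5 mol %), THF, −20 °C → rt
Reagents that add atoms: none
Why: Copper-catalysed Grignard–tosylate cross-coupling (Fouquet–Schlosser variant of the Kochi coupling) joins the C3 and C6 units, magnesium inserting only into the C–Br bond of 17 and the C–Cl bond being inert to the cuprate at this temperature, while the stereocentre lies β to the reacting carbon and is not involved.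

Step 10
Reactants: 19 (S)-tert-butyl[(9-chloro-2-methylnonyl)oxy]dimethylsilane; 20 tert-butyl [(2-nitrophenyl)sulfonyl]carbamate
Product: 22 tert-butyl {(8S)-9-[(tert-butyldimethylsilyl)oxy]-8-methylnonyl}[(2-nitrophenyl)sulfonyl]carbamate, via primary iodide 21 (not isolated)
Conditions: K2CO3, NaI (20 mol %), DMF, 65 °C
Reagents that add atoms: none
Why: Alkylation of the acidic N-Boc nosylamide (Fukuyama amine synthesis) under Finkelstein catalysis introduces the ring nitrogen at the unhindered chain end, and the Boc group rules out a second alkylation.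

Step 11
Reactants: 22 tert-butyl {(8S)-9-[(tert-butyldimethylsilyl)oxy]-8-methylnonyl}[(2-nitrophenyl)sulfonyl]carbamate
Product: 23 N-[(8S)-9-hydroxy-8-methylnonyl]-2-nitrobenzenesulfonamide
Conditions: 3 M HCl in MeOH, 0 °C → rt
Reagents that add atoms: none
Why: Acidolysis removes both acid-labile groups in one operation, the Boc group by loss of isobutene and CO2 and the primary silyl ether by methanolysis, whereas the nosylamide is inert to acid.

Step 12
Reactants: 23 N-[(8S)-9-hydroxy-8-methylnonyl]-2-nitrobenzenesulfonamide
Product: 24 (3S)-3-methyl-1-[(2-nitrophenyl)sulfonyl]azecane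
Conditions: PPh3, DIAD, toluene–THF, rt; 23 added slowly, final 0.01 M
Reagents that add atoms: none
Why: Intramolecular Fukuyama–Mitsunobu N-alkylation, a 10-exo-tet closure known for eight- to ten-membered N-nosyl azacycles, takes place at the CH2–O carbon and not at the neighbouring stereocentre, and slow addition at high dilution favours ring closure over dimerisation.

Step 13
Reactants: 24 (3S)-3-methyl-1-[(2-nitrophenyl)sulfonyl]azecane
Product: 25 (S)-3-methylazecane
Conditions: PhSH, K2CO3, DMF, rt; acid–base extraction
Reagents that add atoms: none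
Why: In the Fukuyama denosylation the thiolate adds to the nitroarene at the sulfonyl-bearing carbon (SNAr via a Meisenheimer adduct) and loss of SO2 frees the secondary amine under conditions that touch nothing else.

Step 14
Reactants: 25 (S)-3-methylazecane; 26 acrylonitrile
Product: 27 3-[(3S)-3-methylazecan-1-yl]propanenitrile
Conditions: MeOH, rt → 50 °C
Reagents that add atoms: none
Why: Aza-Michael addition (cyanoethylation) of the secondary amine installs the three-carbon arm without any risk of quaternisation and without by-products.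

Step 15
Reactants: 27 3-[(3S)-3-methylazecan-1-yl]propanenitrile
Product: 28 3-[(3S)-3-methylazecan-1-yl]propan-1-amine
Conditions: LiAlH4, Et2O, 0 °C → rt; H2O, 15% NaOH, H2O
Reagents that add atoms: none
Why: Hydride reduction of the nitrile to the primary amine is fast at low temperature, which keeps retro-Michael loss of acrylonitrile from the β-aminonitrile in check.

Step 16
Reactants: 12 5-allyl-6,7-dimethoxyquinoline
Product: 30 2-(6,7-dimethoxyquinolin-5-yl)acetaldehyde, via glycol 29 (not isolated)
Conditions: OsO4 (2 mol %), NaIO4 (4 equiv), 2,6-lutidine, dioxane–H2O 3:1, rt; used at once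
Reagents that add atoms: OsO4, O=[Os](=O)(=O)=O (catalytic oxygen carrier); NaIO4, [Na+].[O-]I(=O)(=O)=O (stoichiometric oxygen source)
Why: Lemieux–Johnson oxidation dihydroxylates the only alkene and cleaves the glycol 29 in the same flask, 2,6-lutidine buffering the medium, and the enolisable arylacetaldehyde is used at once.

Step 17
Reactants: 30 2-(6,7-dimethoxyquinolin-5-yl)acetaldehyde (2.2 equiv); 28 3-[(3S)-3-methylazecan-1-yl]propan-1-amine
Product: 32 (3S)-1-{3-[3,4-bis(6,7-dimethoxyquinolin-5-yl)-1H-pyrrol-1-yl]propyl}-3-methylazecane, via imine 31 (not isolated)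
Conditions: AgOAc (3 equiv), NaOAc, THF, 60 °C, Ar
Reagents that add atoms: none
Why: This is the AgOAc-mediated oxidative pyrrole synthesis from a primary amine and two molecules of an arylacetaldehyde, in which imine 31 tautomerises to its enamine, one-electron oxidation by monovalent silver couples two β-carbons (pyrrole C3–C4), and the dimer closes on one nitrogen in Paal–Knorr fashion and aromatises, the symmetry of the product removing any regiochemical question.

Step 18
Reactants: 32 (3S)-1-{3-[3,4-bis(6,7-dimethoxyquinolin-5-yl)-1H-pyrrol-1-yl]propyl}-3-methylazecane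
Product: 33 target
Conditions: BBr3 (12 equiv), CH2Cl2, −78 °C → rt; degassed H2O, pH 7–8 under Ar; reversed-phase chromatography
Reagents that add atoms: none
Why: In this Lewis-acid cleavage of aryl methyl ethers, once the three basic nitrogens are saturated BBr3 binds each methoxy oxygen and bromide removes the methyl group by SN2, hydrolysis of the aryl borates then frees the two catechols, and the remote stereocentre is untouched.

Compound list

1 | 3-bromopyridin-2-ol | Oc1ncccc1Br | starting material
2 | 3-bromo-2-[(trimethylsilyl)oxy]pyridine | C[Si](C)(C)Oc1ncccc1Br | intermediate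
3 | 3-lithio-2-[(trimethylsilyl)oxy]pyridine (not isolated) | C[Si](C)(C)Oc1ncccc1[Li] | intermediate
4 | lithium 3-(trimethylsilyl)pyridin-2-olate (not isolated) | [Li+].[O-]c1ncccc1[Si](C)(C)C | intermediate
5 | 3-(trimethylsilyl)pyridin-2-yl trifluoromethanesulfonate | C[Si](C)(C)c1cccnc1OS(=O)(=O)C(F)(F)F | intermediate
6 | 3,4-dimethoxyfuran | COc1cocc1OC | starting material
7 | allyl bromide | C=CCBr | starting material
8 | 2-lithio-3,4-dimethoxyfuran (not isolated) | [Li]c1occ(OC)c1OC | intermediate
9 | 2-allyl-3,4-dimethoxyfuran | C=CCc1occ(OC)c1OC | intermediate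
10 | 2,3-pyridyne (2,3-didehydropyridine, not isolated) | C1#CC=CC=N1 | intermediate
11 | (±)-5-allyl-6,7-dimethoxy-5,8-dihydro-5,8-epoxyquinoline (racemate, one enantiomer drawn) | C=CC[C@]12O[C@H](C(OC)=C1OC)c1ncccc12 | intermediate
12 | 5-allyl-6,7-dimethoxyquinoline | C=CCc1c(OC)c(OC)cc2ncccc12 | intermediate
13 | methyl (R)-3-hydroxy-2-methylpropanoate | C[C@H](CO)C(=O)OC | starting material
14 | methyl (R)-3-[(tert-butyldimethylsilyl)oxy]-2-methylpropanoate | C[C@H](CO[Si](C)(C)C(C)(C)C)C(=O)OC | intermediate
15 | (S)-3-[(tert-butyldimethylsilyl)oxy]-2-methylpropan-1-ol | C[C@H](CO[Si](C)(C)C(C)(C)C)CO | intermediate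
16 | (R)-3-[(tert-butyldimethylsilyl)oxy]-2-methylpropyl 4-methylbenzenesulfonate | C[C@H](CO[Si](C)(C)C(C)(C)C)COS(=O)(=O)c1ccc(C)cc1 | intermediate
17 | 1-bromo-6-chlorohexane | ClCCCCCCBr | starting material
18 | 6-chlorohexylmagnesium bromide (not isolated) | ClCCCCCC[Mg]Br | intermediate
19 | (S)-tert-butyl[(9-chloro-2-methylnonyl)oxy]dimethylsilane | C[C@H](CO[Si](C)(C)C(C)(C)C)CCCCCCCCl | intermediate
20 | tert-butyl [(2-nitrophenyl)sulfonyl]carbamate | CC(C)(C)OC(=O)NS(=O)(=O)c1ccccc1[N+](=O)[O-] | starting material
21 | (S)-tert-butyl[(9-iodo-2-methylnonyl)oxy]dimethylsilane (not isolated) | C[C@H](CO[Si](C)(C)C(C)(C)C)CCCCCCCI | intermediate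
22 | tert-butyl {(8S)-9-[(tert-butyldimethylsilyl)oxy]-8-methylnonyl}[(2-nitrophenyl)sulfonyl]carbamate | C[C@H](CO[Si](C)(C)C(C)(C)C)CCCCCCCN(C(=O)OC(C)(C)C)S(=O)(=O)c1ccccc1[N+](=O)[O-] | intermediate
23 | N-[(8S)-9-hydroxy-8-methylnonyl]-2-nitrobenzenesulfonamide | C[C@H](CO)CCCCCCCNS(=O)(=O)c1ccccc1[N+](=O)[O-] | intermediate
24 | (3S)-3-methyl-1-[(2-nitrophenyl)sulfonyl]azecane | C[C@H]1CCCCCCCN(S(=O)(=O)c2ccccc2[N+](=O)[O-])C1 | intermediate
25 | (S)-3-methylazecane | C[C@H]1CCCCCCCNC1 | intermediate
26 | acrylonitrile | C=CC#N | starting material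
27 | 3-[(3S)-3-methylazecan-1-yl]propanenitrile | C[C@H]1CCCCCCCN(CCC#N)C1 | intermediate
28 | 3-[(3S)-3-methylazecan-1-yl]propan-1-amine | C[C@H]1CCCCCCCN(CCCN)C1 | intermediate
29 | (±)-3-(6,7-dimethoxyquinolin-5-yl)propane-1,2-diol (not isolated) | OCC(O)Cc1c(OC)c(OC)cc2ncccc12 | intermediate
30 | 2-(6,7-dimethoxyquinolin-5-yl)acetaldehyde | O=CCc1c(OC)c(OC)cc2ncccc12 | intermediate
31 | N-{3-[(3S)-3-methylazecan-1-yl]propyl}-2-(6,7-dimethoxyquinolin-5-yl)ethan-1-imine (not isolated) | C[C@H]1CCCCCCCN(CCCN=CCc2c(OC)c(OC)cc3ncccc23)C1 | intermediate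
32 | (3S)-1-{3-[3,4-bis(6,7-dimethoxyquinolin-5-yl)-1H-pyrrol-1-yl]propyl}-3-methylazecane | C[C@H]1CCCCCCCN(CCCn2cc(-c3c(OC)c(OC)cc4ncccc34)c(-c3c(OC)c(OC)cc4ncccc34)c2)C1 | intermediate
33 | 5,5'-(1-{3-[(3S)-3-methylazecan-1-yl]propyl}-1H-pyrrole-3,4-diyl)bis(quinoline-6,7-diol) | C[C@H]1CCCCCCCN(CCCn2cc(-c3c(O)c(O)cc4ncccc34)c(-c3c(O)c(O)cc4ncccc34)c2)C1 | target

Total step count: 18.

Longest linear sequence: 12 steps (13 → 14 → 15 → 16 → 19 → 22 → 23 → 24 → 25 → 27 → 28 → 32 → 33; steps 6–15, 17 and 18). The quinoline branch runs over seven steps from 1 to 33 (steps 1, 2, 4, 5, 16, 17 and 18).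

Steps most likely to fail

1. Step 4. The unsymmetrical furan may add in both orientations with little preference. The short-lived hetaryne may also be consumed by fluoride, by pyridine nitrogen or by self-reaction faster than by the diene.
Fallback, setting out from allyl bromide 7 and rejoining at 12: the C5 carbon is placed by a sigmatropic shift on a preformed quinoline.
   - A Skraup reaction of purchased 4-amino-2-methoxyphenol (glycerol, H2SO4, sodium 3-nitrobenzenesulfonate, 135 °C) closes para to the methoxy group and should give 7-methoxyquinolin-6-ol F1.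
   - O-Allylation with 7 (K2CO3, DMF) gives 6-(allyloxy)-7-methoxyquinoline F2.
   - Aromatic Claisen rearrangement (N,N-diethylaniline, 190 °C) can deliver the allyl group only to C5, because C7 is blocked. It gives 5-allyl-7-methoxyquinolin-6-ol F3.
   - O-Methylation (MeI, K2CO3, acetone) leads to 12.

2. Step 5. Lewis-acid-induced opening of the oxygen bridge, followed by tautomerisation to a phenol, may outrun oxygen transfer to titanium. The acid-labile enol ethers may also be hydrolysed during work-up.
Fallback, setting out from 11 and rejoining at 12: the isomerisation is made the intended path.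
   - Catalytic camphorsulfonic acid in CH2Cl2 ionises the tertiary C5–O bond, which is conjugated with the C6=C7 enol ether. Loss of H8 should give 5-allyl-6,7-dimethoxyquinolin-8-ol F4.
   - Triflation (Tf2O, pyridine) gives 5-allyl-6,7-dimethoxyquinolin-8-yl trifluoromethanesulfonate F5.
   - Palladium-catalysed formate reduction of the aryl triflate (Pd(OAc)2, PPh3, HCO2H, Et3N, DMF, 60 °C) removes the oxygen function and gives 12.

3. Step 17. Coupling of two hindered enamine-derived radicals may be slow, silver may be tied up by the three basic nitrogens, and aldol self-condensation of the aldehyde may take over.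
Fallback, setting out from 30 (with 25 as the amine) and rejoining at 32: the oxidative coupling is replaced by a sigmatropic C–C bond formation.
   - Hydrazine hydrate (0.5 equiv, EtOH) converts 30 into the azine 1,2-bis[2-(6,7-dimethoxyquinolin-5-yl)ethylidene]hydrazine F6.
   - A Piloty–Robinson reaction (PhCOCl, pyridine, 170 °C) proceeds by N,N'-diacylation, [3,3] shift of the bis-enehydrazide and cyclisation. It gives [3,4-bis(6,7-dimethoxyquinolin-5-yl)-1H-pyrrol-1-yl](phenyl)methanone F7.
   - Hydrolysis (NaOH, MeOH–H2O) gives 5,5'-(1H-pyrrole-3,4-diyl)bis(6,7-dimethoxyquinoline) F8.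
   - N-Alkylation (NaH, 1-bromo-3-chloropropane, DMF) gives 5,5'-[1-(3-chloropropyl)-1H-pyrrole-3,4-diyl]bis(6,7-dimethoxyquinoline) F9.
   - Amination with 25 (K2CO3, NaI, MeCN, 80 °C) gives 32. Steps 14 and 15 are then not needed.

Further compounds

F1 | step 4 | 7-methoxyquinolin-6-ol | COc1cc2ncccc2cc1O
F2 | step 4 | 6-(allyloxy)-7-methoxyquinoline | C=CCOc1cc2cccnc2cc1OC
F3 | step 4 | 5-allyl-7-methoxyquinolin-6-ol | C=CCc1c(O)c(OC)cc2ncccc12
F4 | step 5 | 5-allyl-6,7-dimethoxyquinolin-8-ol | C=CCc1c(OC)c(OC)c(O)c2ncccc12
F5 | step 5 | 5-allyl-6,7-dimethoxyquinolin-8-yl trifluoromethanesulfonate | C=CCc1c(OC)c(OC)c(OS(=O)(=O)C(F)(F)F)c2ncccc12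
F6 | step 17 | 1,2-bis[2-(6,7-dimethoxyquinolin-5-yl)ethylidene]hydrazine | C(C=NN=CCc1c(OC)c(OC)cc2ncccc12)c1c(OC)c(OC)cc2ncccc12
F7 | step 17 | [3,4-bis(6,7-dimethoxyquinolin-5-yl)-1H-pyrrol-1-yl](phenyl)methanone | O=C(c1ccccc1)n1cc(-c2c(OC)c(OC)cc3ncccc23)c(-c2c(OC)c(OC)cc3ncccc23)c1
F8 | step 17 | 5,5'-(1H-pyrrole-3,4-diyl)bis(6,7-dimethoxyquinoline) | [nH]1cc(-c2c(OC)c(OC)cc3ncccc23)c(-c2c(OC)c(OC)cc3ncccc23)c1
F9 | step 17 | 5,5'-[1-(3-chloropropyl)-1H-pyrrole-3,4-diyl]bis(6,7-dimethoxyquinoline) | ClCCCn1cc(-c2c(OC)c(OC)cc3ncccc23)c(-c2c(OC)c(OC)cc3ncccc23)c1
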